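(The constants were set for the occasion; the result is computed.)

In a one-step world the rate follows what is left of the charge, but in this flask each turn of the catalyst also sets one released group loose, and free catalyst binds it.

    coupling partner + free catalyst ⇌ catalyst intermediate A (K1 = 71 L mol⁻¹, k1 = 0.46 L mol⁻¹ s⁻¹)
    catalyst intermediate A → released group + catalyst intermediate B (k2 = 0.14 s⁻¹)
    starting material + catalyst intermediate B → catalyst intermediate C (k3 = 0.79 L mol⁻¹ s⁻¹)
    catalyst intermediate C → free catalyst + target (k4 = 0.51 s⁻¹)
    free catalyst + released group ⇌ idle complex, settled at all times (K5 = 62 L mol⁻¹)

starting material 0.62 M; coupling partner 0.930 M; free catalyst 25 mM

- the form that holds most of the catalyst when 10% of the starting material are converted (idle complex / free catalyst / catalyst intermediate C / catalyst intermediate A / catalyst intermediate B)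
- its share of the catalyst then

- amounts and yields of released group count idle complex too
- charge of starting material (flask): 0.62 M

The reckoning here counts turnovers: N is the starting material converted per catalyst charged, and each turnover gives one released group. The ratio q of idle complex to free catalyst stands at balance, so q climbs per turnover by 1.55, the tying number T, the balance constant of the idle complex times the catalyst charge.

In the first instants N and q are near zero. Free catalyst enters catalyst intermediate A at 25.7 min⁻¹ per free catalyst, faster than catalyst intermediate A sheds the released group, at 8.4 min⁻¹, so the catalyst piles up there.

At 10% conversion N is 2.48, and T gives q = 3.84. Taking steady flow through the round, with about 0.868 M of coupling partner left, the forms per free catalyst are 2.73 for catalyst intermediate A, 0.866 for catalyst intermediate B and 0.748 for catalyst intermediate C. Catalyst intermediate A is thus the resting state of the working round, but the idle complex, outside the round, stands above it, with 41.9% of the catalyst against 29.7%.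

Counted on to the end of the charge of starting material, the limiting reagent, N reaches 24.8 and q reaches 38.4.

The forecast names the idle complex at 40%, “with A close behind”.

The simulation gives the idle complex at 38.0% and catalyst intermediate A at 31.7%. The reading of q is 3.41, lower than the 3.84 counted with T = 1.55, and the count did not take out the 9.50 mM of released group held in the idle complex. The tying of free catalyst with released group holds the rate down. Striking it out sets T to zero, and the run without the idle complex goes, at 10% conversion, at 1.56 times the actual rate.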